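## Retrosynthetic overview

1. Target 26 ⇒ C8 alcohol 22 + side-chain acid 24 (esterification last).
2. 22 ⇒ bromo-enal 19: the C6–C7 bond is formed by a visible-light-driven, Cr-catalysed intramolecular Barbier allylation that closes the ten-membered ring and sets C6/C7; the γ-lactone then closes.
3. 19 ⇒ C7 aldehyde 14 + methyl acrylate (Morita–Baylis–Hillman, SN2′ bromination); the furanone of 11 ⇒ α′-hydroxy ynone 10 (Au(I) 5-endo cyclisation).
4. 10 ⇒ lactone 6 + acetylide of (Z)-enynol 7; 6 ⇒ (R)-γ-hydroxymethyl-γ-butyrolactone 1 (C8 purchased; C10 set anti to it by enolate methylation/hydroxylation).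
5. Ring order: 3(2H)-furanone, then ten-membered carbocycle, then α-methylene-γ-lactone.

Assumptions: 1 (D-glutamic acid pool), 7 and 23 (both vitamin A industry building blocks) are taken as commercial. Tr = trityl, TBS = tert-butyldimethylsilyl, TBSO = tert-butyldimethylsilyloxy. Positions C1–C15 follow germacrane numbering of the target. CIP labels at C7 change with the O-substituents at C6/C8 while the spatial arrangement stays that of the target.

## Route

Step 1
Reactants: 1 (R)-5-(hydroxymethyl)dihydrofuran-2(3H)-one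
Product: 2 (R)-5-[(trityloxy)methyl]dihydrofuran-2(3H)-one
Conditions: TrCl, Et3N, DMAP (cat.), CH2Cl2, rt
Reagents that add atoms: trityl chloride, ClC(c1ccccc1)(c1ccccc1)c1ccccc1
Why: Selective SN1-type tritylation of the primary alcohol leaves the purchased stereocentre (future C8) untouched and installs the bulky group that shields one lactone face in steps 2–3.

Step 2
Reactants: 2 (R)-5-[(trityloxy)methyl]dihydrofuran-2(3H)-one
Product: 4 (3S,5R)-3-methyl-5-[(trityloxy)methyl]dihydrofuran-2(3H)-one, via lithium enolate 3 (not isolated)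
Conditions: LDA, THF, −78 °C; MeI, −78 → −40 °C
Reagents that add atoms: methyl iodide, CI
Why: Lactone enolate alkylation occurs anti to the CH2OTr group to give mainly the trans epimer; the C3 configuration is erased again in step 3, so the ratio is immaterial.

Step 3
Reactants: 4 (3S,5R)-3-methyl-5-[(trityloxy)methyl]dihydrofuran-2(3H)-one
Product: 6 (3S,5R)-3-hydroxy-3-methyl-5-[(trityloxy)methyl]dihydrofuran-2(3H)-one, via lithium enolate 5 (not isolated)
Conditions: LDA, THF, −78 °C; MoOPH, −78 → −30 °C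
Reagents that add atoms: MoOPH (oxodiperoxymolybdenum·pyridine·HMPA), O=[Mo]12(OO1)OO2.c1ccncc1.CN(C)P(=O)(N(C)C)N(C)C
Why: Vedejs-type electrophilic hydroxylation of the tetrasubstituted enolate takes place on the face anti to CH2OTr, so the tertiary carbinol (future C10, S) is set by the purchased centre (OH trans to CH2OTr).

Step 4
Reactants: 7 (Z)-3-methylpent-2-en-4-yn-1-ol
Product: 8 tert-butyldimethyl{[(Z)-3-methylpent-2-en-4-yn-1-yl]oxy}silane
Conditions: TBSCl, imidazole, DMF, 0 °C → rt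
Reagents that add atoms: tert-butyldimethylsilyl chloride, CC(C)(C)[Si](C)(C)Cl
Why: Standard silylation masks the allylic alcohol, which would otherwise cyclise onto the alkyne to a furan; the Z geometry (future C4=C5) is bought.

Step 5
Reactants: 6 (3S,5R)-3-hydroxy-3-methyl-5-[(trityloxy)methyl]dihydrofuran-2(3H)-one; 8 tert-butyldimethyl{[(Z)-3-methylpent-2-en-4-yn-1-yl]oxy}silane
Product: 11 (S)-5-[(Z)-4-(TBSO)but-2-en-2-yl]-2-[(R)-2-hydroxy-3-(trityloxy)propyl]-2-methylfuran-3(2H)-one, via lithium acetylide 9 (not isolated), via hydroxy ynone 10 (not isolated)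
Conditions: 8 (2.3 equiv), n-BuLi (2.2 equiv), THF, −78 °C; 6, −78 → −30 °C; AcOH; crude in toluene, Ph3PAuCl/AgOTf (3 mol%), rt
Reagents that add atoms: none
Why: Acetylide addition to the non-enolisable lactone stops at the lactol alkoxide (the first equivalent only deprotonates the tertiary OH), work-up releases the α′-hydroxy ynone, and cationic Au(I) induces 5-endo-dig oxa-cyclisation (cycloisomerisation) through the tertiary OH to the 3(2H)-furanone without touching a stereocentre.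

Step 6
Reactants: 11 (S)-5-[(Z)-4-(TBSO)but-2-en-2-yl]-2-[(R)-2-hydroxy-3-(trityloxy)propyl]-2-methylfuran-3(2H)-one
Product: 12 (S)-5-[(Z)-4-(TBSO)but-2-en-2-yl]-2-[(R)-2-(TBSO)-3-(trityloxy)propyl]-2-methylfuran-3(2H)-one
Conditions: TBSOTf, 2,6-lutidine, CH2Cl2, −78 °C
Reagents that add atoms: tert-butyldimethylsilyl triflate, CC(C)(C)[Si](C)(C)OS(=O)(=O)C(F)(F)F
Why: Silyl triflate protection of the hindered secondary C8 alcohol blocks it from oxidation in step 8 and from competing 8,12-lactonisation in step 13.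

Step 7
Reactants: 12 (S)-5-[(Z)-4-(TBSO)but-2-en-2-yl]-2-[(R)-2-(TBSO)-3-(trityloxy)propyl]-2-methylfuran-3(2H)-one
Product: 13 (S)-5-[(Z)-4-(TBSO)but-2-en-2-yl]-2-[(R)-2-(TBSO)-3-hydroxypropyl]-2-methylfuran-3(2H)-one
Conditions: HCO2H/Et2O (1:1), 0 °C → rt, 30 min; aq NaHCO3
Reagents that add atoms: none
Why: The trityl ether ionises (SN1 solvolysis) much faster than TBS ethers under formic acid/ether, so only the primary C7 alcohol is released.

Step 8
Reactants: 13 (S)-5-[(Z)-4-(TBSO)but-2-en-2-yl]-2-[(R)-2-(TBSO)-3-hydroxypropyl]-2-methylfuran-3(2H)-one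
Product: 14 (R)-2-(TBSO)-3-{(S)-5-[(Z)-4-(TBSO)but-2-en-2-yl]-2-methyl-3-oxo-2,3-dihydrofuran-2-yl}propanal
Conditions: Dess–Martin periodinane, CH2Cl2, 0 °C; used crude
Reagents that add atoms: none
Why: Dess–Martin oxidation gives the α-silyloxy aldehyde under non-basic conditions, so C8 is not epimerised.

Step 9
Reactants: 14 (R)-2-(TBSO)-3-{(S)-5-[(Z)-4-(TBSO)but-2-en-2-yl]-2-methyl-3-oxo-2,3-dihydrofuran-2-yl}propanal; 15 methyl acrylate
Product: 16 methyl (4R)-4-(TBSO)-5-{(S)-5-[(Z)-4-(TBSO)but-2-en-2-yl]-2-methyl-3-oxo-2,3-dihydrofuran-2-yl}-3-hydroxy-2-methylidenepentanoate (C3 epimer mixture)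
Conditions: 15 (10 equiv), quinuclidine (0.3 equiv), MeOH (2 equiv), rt, 2–4 d
Reagents that add atoms: none
Why: Morita–Baylis–Hillman reaction attaches C11–C13 to the C7 aldehyde; the new carbinol centre is formed unselectively but is destroyed in step 10.

Step 10
Reactants: 16 methyl (4R)-4-(TBSO)-5-{(S)-5-[(Z)-4-(TBSO)but-2-en-2-yl]-2-methyl-3-oxo-2,3-dihydrofuran-2-yl}-3-hydroxy-2-methylidenepentanoate
Product: 17 methyl (2Z,4R)-2-(bromomethyl)-4-(TBSO)-5-{(S)-5-[(Z)-4-(TBSO)but-2-en-2-yl]-2-methyl-3-oxo-2,3-dihydrofuran-2-yl}pent-2-enoate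
Conditions: NBS, Me2S, CH2Cl2, 0 °C; then 16, 0 °C → rt
Reagents that add atoms: N-bromosuccinimide, O=C1CCC(=O)N1Br
Why: Corey–Kim-type activation of the allylic alcohol followed by SN2′ attack of bromide gives the thermodynamically preferred (Z)-2-(bromomethyl)enoate by allylic transposition.

Step 11
Reactants: 17 methyl (2Z,4R)-2-(bromomethyl)-4-(TBSO)-5-{(S)-5-[(Z)-4-(TBSO)but-2-en-2-yl]-2-methyl-3-oxo-2,3-dihydrofuran-2-yl}pent-2-enoate
Product: 18 methyl (2Z,4R)-2-(bromomethyl)-4-(TBSO)-5-{(S)-5-[(Z)-4-hydroxybut-2-en-2-yl]-2-methyl-3-oxo-2,3-dihydrofuran-2-yl}pent-2-enoate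
Conditions: CSA (10 mol%), MeOH/CH2Cl2 (1:1), 0 °C
Reagents that add atoms: none
Why: Acid-catalysed methanolysis cleaves the primary allylic TBS ether far faster than the hindered secondary one, and the amine- and fluoride-free medium spares the allylic bromide.

Step 12
Reactants: 18 methyl (2Z,4R)-2-(bromomethyl)-4-(TBSO)-5-{(S)-5-[(Z)-4-hydroxybut-2-en-2-yl]-2-methyl-3-oxo-2,3-dihydrofuran-2-yl}pent-2-enoate
Product: 19 methyl (2Z,4R)-2-(bromomethyl)-4-(TBSO)-5-{(S)-2-methyl-3-oxo-5-[(Z)-4-oxobut-2-en-2-yl]-2,3-dihydrofuran-2-yl}pent-2-enoate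
Conditions: Dess–Martin periodinane, CH2Cl2, 0 °C; used at once
Reagents that add atoms: none
Why: Dess–Martin oxidation of the allylic alcohol gives the (Z)-enal without the base or heat that would isomerise the C4=C5 bond.

Step 13
Reactants: 19 methyl (2Z,4R)-2-(bromomethyl)-4-(TBSO)-5-{(S)-2-methyl-3-oxo-5-[(Z)-4-oxobut-2-en-2-yl]-2,3-dihydrofuran-2-yl}pent-2-enoate
Product: 21 (4Z,6R,7S,8R,10S)-8-(TBSO)-1-oxo-3,10-epoxygermacra-2,4,11(13)-trien-12,6-olide, via hydroxy ester 20 (not isolated)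
Conditions: CrCl2 (15 mol%), 9-mesityl-10-methylacridinium perchlorate (3 mol%), Hantzsch ester (1.3 equiv), 2,6-lutidine (1.5 equiv), DMF/MeCN, 450 nm LEDs, rt, 19 added over 10 h (2 mM); then TsOH·H2O (10 mol%), CH2Cl2, rt
Reagents that add atoms: none
Why: Proposed new method: a chromium/acridinium dual-catalytic reductive Barbier macrocyclisation in which the excited acridinium is quenched by the Hantzsch ester, the acridinyl radical (about −0.6 V) reduces Cr(III) to Cr(II) but not the enal/furanone chromophore, Cr(II) turns the activated allylic bromide into an allyl–Cr(III) species that adds to the enal carbonyl through a closed six-membered chair transition state, and lutidinium protonation frees the alkoxide so that Cr turns over; the C6–C7 bond closes the ten-membered ring with C5 and C8 pseudo-equatorial (6,7-anti, hence the trans-lactone after acid lactonisation), and the C8 OTBS centre with the rigid (S)-C10 furanone/Z-alkene arc is expected to select the alkene face that puts H-7 cis to H-8 (target configuration at C6 and C7); the closest known reactions are stoichiometric CrCl2 Nozaki–Hiyama allylation macrocyclisations of 2-(bromomethyl)enoates onto aldehydes and intermolecular Cr/photoredox allylation of aldehydes.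

Step 14
Reactants: 21 (4Z,6R,7S,8R,10S)-8-(TBSO)-1-oxo-3,10-epoxygermacra-2,4,11(13)-trien-12,6-olide
Product: 22 (4Z,6R,7R,8R,10S)-8-hydroxy-1-oxo-3,10-epoxygermacra-2,4,11(13)-trien-12,6-olide
Conditions: HF·pyridine, THF, 0 °C → rt
Reagents that add atoms: none
Why: Fluoride-driven desilylation under mildly acidic conditions frees the C8 alcohol without base-induced translactonisation or conjugate addition to the α-methylene lactone.

Step 15
Reactants: 23 (E)-4-acetoxy-2-methylbut-2-enal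
Product: 24 (E)-4-acetoxy-2-methylbut-2-enoic acid
Conditions: NaClO2, NaH2PO4, 2-methyl-2-butene, t-BuOH/H2O, 0 °C → rt
Reagents that add atoms: sodium chlorite, [Na+].[O-]Cl=O
Why: Pinnick oxidation converts the enal into the acid under buffered conditions that keep the allylic acetate and the E geometry.

Step 16
Reactants: 22 (4Z,6R,7R,8R,10S)-8-hydroxy-1-oxo-3,10-epoxygermacra-2,4,11(13)-trien-12,6-olide; 24 (E)-4-acetoxy-2-methylbut-2-enoic acid
Product: 26 (4Z,6R,7R,8R,10S)-8-[(E)-4-acetoxy-2-methylbut-2-enoyloxy]-1-oxo-3,10-epoxygermacra-2,4,11(13)-trien-12,6-olide, via mixed anhydride 25 (not isolated)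
Conditions: 24, 2,4,6-trichlorobenzoyl chloride, Et3N, THF, rt; then 22, DMAP, toluene, rt
Reagents that add atoms: none
Why: Yamaguchi esterification acylates the hindered secondary C8 alcohol with retention (the C–O bond is not broken) and without isomerising the tiglate-type double bond.

## Compound list

1 | (R)-5-(hydroxymethyl)dihydrofuran-2(3H)-one | OC[C@H]1CCC(=O)O1 | starting material
2 | (R)-5-[(trityloxy)methyl]dihydrofuran-2(3H)-one | c1ccccc1C(c1ccccc1)(c1ccccc1)OC[C@H]1CCC(=O)O1 | intermediate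
3 | lithium enolate of 2 (not isolated) | [Li]OC1=CC[C@H](COC(c2ccccc2)(c2ccccc2)c2ccccc2)O1 | intermediate
4 | (3S,5R)-3-methyl-5-[(trityloxy)methyl]dihydrofuran-2(3H)-one (trans) | c1ccccc1C(c1ccccc1)(c1ccccc1)OC[C@H]1C[C@H](C)C(=O)O1 | intermediate
5 | lithium enolate of 4 (not isolated) | [Li]OC1=C(C)C[C@H](COC(c2ccccc2)(c2ccccc2)c2ccccc2)O1 | intermediate
6 | (3S,5R)-3-hydroxy-3-methyl-5-[(trityloxy)methyl]dihydrofuran-2(3H)-one (OH trans to CH2OTr) | c1ccccc1C(c1ccccc1)(c1ccccc1)OC[C@H]1C[C@](C)(O)C(=O)O1 | intermediate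
7 | (Z)-3-methylpent-2-en-4-yn-1-ol | C#C/C(C)=C\CO | starting material
8 | tert-butyldimethyl{[(Z)-3-methylpent-2-en-4-yn-1-yl]oxy}silane | C#C/C(C)=C\CO[Si](C)(C)C(C)(C)C | intermediate
9 | lithium acetylide of 8 (not isolated) | [Li]C#C/C(C)=C\CO[Si](C)(C)C(C)(C)C | intermediate
10 | (2R,4S,8Z)-10-(TBSO)-2,4-dihydroxy-4,8-dimethyl-1-(trityloxy)dec-8-en-6-yn-5-one (not isolated) | CC(C)(C)[Si](C)(C)OC/C=C(/C)C#CC(=O)[C@@](C)(O)C[C@@H](O)COC(c1ccccc1)(c1ccccc1)c1ccccc1 | intermediate
11 | (S)-5-[(Z)-4-(TBSO)but-2-en-2-yl]-2-[(R)-2-hydroxy-3-(trityloxy)propyl]-2-methylfuran-3(2H)-one | CC(C)(C)[Si](C)(C)OC/C=C(/C)C1=CC(=O)[C@](C)(C[C@@H](O)COC(c2ccccc2)(c2ccccc2)c2ccccc2)O1 | intermediate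
12 | (S)-5-[(Z)-4-(TBSO)but-2-en-2-yl]-2-[(R)-2-(TBSO)-3-(trityloxy)propyl]-2-methylfuran-3(2H)-one | CC(C)(C)[Si](C)(C)OC/C=C(/C)C1=CC(=O)[C@](C)(C[C@@H](O[Si](C)(C)C(C)(C)C)COC(c2ccccc2)(c2ccccc2)c2ccccc2)O1 | intermediate
13 | (S)-5-[(Z)-4-(TBSO)but-2-en-2-yl]-2-[(R)-2-(TBSO)-3-hydroxypropyl]-2-methylfuran-3(2H)-one | CC(C)(C)[Si](C)(C)OC/C=C(/C)C1=CC(=O)[C@](C)(C[C@@H](O[Si](C)(C)C(C)(C)C)CO)O1 | intermediate
14 | (R)-2-(TBSO)-3-{(S)-5-[(Z)-4-(TBSO)but-2-en-2-yl]-2-methyl-3-oxo-2,3-dihydrofuran-2-yl}propanal | CC(C)(C)[Si](C)(C)OC/C=C(/C)C1=CC(=O)[C@](C)(C[C@@H](O[Si](C)(C)C(C)(C)C)C=O)O1 | intermediate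
15 | methyl acrylate | C=CC(=O)OC | starting material
16 | methyl (4R)-4-(TBSO)-5-{(S)-5-[(Z)-4-(TBSO)but-2-en-2-yl]-2-methyl-3-oxo-2,3-dihydrofuran-2-yl}-3-hydroxy-2-methylidenepentanoate (both C3 epimers) | CC(C)(C)[Si](C)(C)OC/C=C(/C)C1=CC(=O)[C@](C)(C[C@@H](O[Si](C)(C)C(C)(C)C)C(O)C(=C)C(=O)OC)O1 | intermediate
17 | methyl (2Z,4R)-2-(bromomethyl)-4-(TBSO)-5-{(S)-5-[(Z)-4-(TBSO)but-2-en-2-yl]-2-methyl-3-oxo-2,3-dihydrofuran-2-yl}pent-2-enoate | CC(C)(C)[Si](C)(C)OC/C=C(/C)C1=CC(=O)[C@](C)(C[C@@H](O[Si](C)(C)C(C)(C)C)/C=C(\CBr)C(=O)OC)O1 | intermediate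
18 | methyl (2Z,4R)-2-(bromomethyl)-4-(TBSO)-5-{(S)-5-[(Z)-4-hydroxybut-2-en-2-yl]-2-methyl-3-oxo-2,3-dihydrofuran-2-yl}pent-2-enoate | OC/C=C(/C)C1=CC(=O)[C@](C)(C[C@@H](O[Si](C)(C)C(C)(C)C)/C=C(\CBr)C(=O)OC)O1 | intermediate
19 | methyl (2Z,4R)-2-(bromomethyl)-4-(TBSO)-5-{(S)-2-methyl-3-oxo-5-[(Z)-4-oxobut-2-en-2-yl]-2,3-dihydrofuran-2-yl}pent-2-enoate | O=C/C=C(/C)C1=CC(=O)[C@](C)(C[C@@H](O[Si](C)(C)C(C)(C)C)/C=C(\CBr)C(=O)OC)O1 | intermediate
20 | methyl 2-[(4Z,6R,7S,8R,10S)-8-(TBSO)-6-hydroxy-4,10-dimethyl-1-oxo-3,10-epoxycyclodeca-2,4-dien-7-yl]acrylate (H-6β, H-7α, 8β-OTBS; not isolated) | C=C(C(=O)OC)[C@H]1[C@H](O)/C=C(/C)C2=CC(=O)[C@](C)(C[C@H]1O[Si](C)(C)C(C)(C)C)O2 | intermediate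
21 | (4Z,6R,7S,8R,10S)-8-(TBSO)-1-oxo-3,10-epoxygermacra-2,4,11(13)-trien-12,6-olide (8-O-TBS ether of 22; trans-lactone, H-6β, H-7α, 8β-OTBS, 10α-Me) | C=C1C(=O)O[C@@H]2/C=C(/C)C3=CC(=O)[C@](C)(C[C@@H](O[Si](C)(C)C(C)(C)C)[C@@H]12)O3 | intermediate
22 | (4Z,6R,7R,8R,10S)-8-hydroxy-1-oxo-3,10-epoxygermacra-2,4,11(13)-trien-12,6-olide | C=C1C(=O)O[C@@H]2/C=C(/C)C3=CC(=O)[C@](C)(C[C@@H](O)[C@@H]12)O3 | intermediate
23 | (E)-4-acetoxy-2-methylbut-2-enal | CC(=O)OC/C=C(\C)C=O | starting material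
24 | (E)-4-acetoxy-2-methylbut-2-enoic acid | CC(=O)OC/C=C(\C)C(=O)O | intermediate
25 | (E)-4-acetoxy-2-methylbut-2-enoic 2,4,6-trichlorobenzoic anhydride (not isolated) | CC(=O)OC/C=C(\C)C(=O)OC(=O)c1c(Cl)cc(Cl)cc1Cl | intermediate
26 | (4Z,6R,7R,8R,10S)-8-[(E)-4-acetoxy-2-methylbut-2-enoyloxy]-1-oxo-3,10-epoxygermacra-2,4,11(13)-trien-12,6-olide (CNP0387534.1) | C=C1C(=O)O[C@@H]2/C=C(/C)C3=CC(=O)[C@](C)(C[C@@H](OC(=O)/C(C)=C/COC(C)=O)[C@@H]12)O3 | target

## Step count and risks

Total steps: 16 (steps 4 and 15 are side branches). Longest linear sequence: 14 steps (1 → 26 through steps 1–3, 5–14 and 16).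

Steps most likely to fail:

Step 13 (the proposed new macrocyclisation). Failure modes are oligomerisation or no closure of the strained ring, sensitised Z→E isomerisation of the enal, and the wrong alkene face at C7; the face selectivity is the least certain point, because simple acyclic models (H-8 inside, attack anti to OTBS) favour the 6,7-bis-epimer and the target relies on ring-conformational control. Fallback with known chemistry: starting from 19, give up the light-driven catalytic turnover and close the same C6–C7 bond by the classical thermal Nozaki–Hiyama/Barbier allylation with a stoichiometric metal (CrCl2 4–6 equiv in THF/DMF at high dilution, with In(0) or Zn(0) as alternative metals). This is the established way to close ten-membered germacranolide rings from 2-(bromomethyl)enoate aldehydes; it gives the hydroxy ester 20, and the same acid lactonisation rejoins the route at 21. It makes no new compound and does not by itself change the facial preference.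

Step 9 (Morita–Baylis–Hillman on a hindered α-silyloxy aldehyde). It may be very slow or erode C8. Fallback: starting from 14, replace amine catalysis by stoichiometric vinylalumination. Methyl propiolate is hydroaluminated (DIBAL-H, NMO, THF, 0 °C) to the α-(methoxycarbonyl)vinylalane, which adds to hindered aldehydes within minutes at 0 °C under non-basic conditions and delivers the same adduct, so the route is rejoined at 16 with no new compound.

Step 5 (acetylide addition to the free-hydroxy lactone and cyclisation). The α-alkoxide may make the lactone sluggish, or lactol/ynone mixtures may cyclise poorly. Fallback: starting from 6, open the lactone with MeNH(OMe)·HCl/i-PrMgCl to the Weinreb amide (2S,4R)-2,4-dihydroxy-N-methoxy-N,2-dimethyl-5-(trityloxy)pentanamide F1. Silylate its secondary alcohol selectively (TBSCl, imidazole) to (2S,4R)-4-(TBSO)-2-hydroxy-N-methoxy-N,2-dimethyl-5-(trityloxy)pentanamide F2. Add lithium acetylide 9 (3 equiv, the first deprotonating the tertiary OH) to obtain, through the chelated tetrahedral intermediate, (2R,4S,8Z)-2,10-bis(TBSO)-4-hydroxy-4,8-dimethyl-1-(trityloxy)dec-8-en-6-yn-5-one F3. The same Au(I) cyclisation then gives 12 directly, rejoining the route at 12 and skipping step 6.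

## Further compounds

F1 | step 5 | (2S,4R)-2,4-dihydroxy-N-methoxy-N,2-dimethyl-5-(trityloxy)pentanamide | CON(C)C(=O)[C@@](C)(O)C[C@@H](O)COC(c1ccccc1)(c1ccccc1)c1ccccc1
F2 | step 5 | (2S,4R)-4-(TBSO)-2-hydroxy-N-methoxy-N,2-dimethyl-5-(trityloxy)pentanamide | CON(C)C(=O)[C@@](C)(O)C[C@@H](O[Si](C)(C)C(C)(C)C)COC(c1ccccc1)(c1ccccc1)c1ccccc1
F3 | step 5 | (2R,4S,8Z)-2,10-bis(TBSO)-4-hydroxy-4,8-dimethyl-1-(trityloxy)dec-8-en-6-yn-5-one | CC(C)(C)[Si](C)(C)OC/C=C(/C)C#CC(=O)[C@@](C)(O)C[C@@H](O[Si](C)(C)C(C)(C)C)COC(c1ccccc1)(c1ccccc1)c1ccccc1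
F0 | step 9 | none | none
F0 | step 13 | none | none
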